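**Plan**
Numbering: phenol carbon C1, chain on C3, methoxy groups on C4 and C5; chain carbons C1' to C17' count outward from C3.
Retrosynthetic cuts, in order: the protecting group on the C1 oxygen; C2'–C3' of the saturated chain; C3–C1'; finally the C1–O bond, traced back to a formyl group.
C2'–C3' lies between two unfunctionalised CH2 groups of the unbranched chain, so each side is a primary alkyl radical that a carboxylic acid gives by loss of CO2: a 2-arylethyl radical (C1', C2') and a straight C15 radical (C3'–C17').
Forward: 5-bromovanillin is O-methylated, its CHO is turned into OH (Baeyer–Villiger) and masked as a MOM ether; a Heck reaction with methyl acrylate at the C–Br carbon, hydrogenation and saponification give the 3-arylpropanoic acid.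
N-Hydroxyphthalimide then esterifies this acid and palmitic acid; the two redox-active esters are joined at C2'–C3' at a nickel-catalysed cathode, and acid removes the MOM group.
No ring is formed and the target has no stereocentre; the E double bond of the Heck product is the only stereo-element on the way and is removed by hydrogenation.

Key step: step 9

**Route**

Step 1
Reactants: 1 5-bromovanillin (3-bromo-4-hydroxy-5-methoxybenzaldehyde)
Product: 2 3-bromo-4,5-dimethoxybenzaldehyde
Conditions: MeI, K2CO3, DMF, rt
Reagents that add atoms: iodomethane, CI
Why: Williamson ether synthesis, in which K2CO3 deprotonates the acidic phenol (para-formyl, ortho-bromo) and the phenoxide displaces iodide from MeI in an SN2 reaction.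

Step 2
Reactants: 2 3-bromo-4,5-dimethoxybenzaldehyde
Product: 4 3-bromo-4,5-dimethoxyphenol, via aryl formate 3 (not isolated)
Conditions: mCPBA, CH2Cl2, 0 °C to rt; aq. Na2S2O3/NaHCO3 wash; then K2CO3 (cat.), MeOH, rt
Reagents that add atoms: mCPBA (3-chloroperoxybenzoic acid), O=C(OO)c1cccc(Cl)c1
Why: Baeyer–Villiger (Dakin-type) oxidation, in which the dimethoxy-substituted aryl group of the Criegee adduct should migrate in preference to hydride to give the aryl formate, which base-catalysed transesterification with methanol cleaves to the phenol.

Step 3
Reactants: 4 3-bromo-4,5-dimethoxyphenol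
Product: 5 1-bromo-2,3-dimethoxy-5-(methoxymethoxy)benzene
Conditions: MOMCl, i-Pr2NEt, CH2Cl2, 0 °C to rt
Reagents that add atoms: chloromethyl methyl ether, COCCl
Why: O-alkylation of the phenol by the highly reactive α-chloro ether under amine base (acetal formation), giving a MOM ether that should survive the basic, reductive and neutral steps that follow.

Step 4
Reactants: 5 1-bromo-2,3-dimethoxy-5-(methoxymethoxy)benzene; 6 methyl acrylate
Product: 7 methyl (E)-3-[2,3-dimethoxy-5-(methoxymethoxy)phenyl]prop-2-enoate
Conditions: Pd(OAc)2 (5 mol %), P(o-tol)3 (12 mol %), Et3N, DMF, 110 °C, sealed tube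
Reagents that add atoms: none
Why: Mizoroki–Heck reaction, in which zerovalent palladium formed in situ adds oxidatively to the C–Br bond, the acrylate inserts syn at its unsubstituted terminus and syn β-hydride elimination gives the E cinnamate, the bulky P(o-tol)3 being the standard ligand for electron-rich, ortho-substituted aryl bromides.

Step 5
Reactants: 7 methyl (E)-3-[2,3-dimethoxy-5-(methoxymethoxy)phenyl]prop-2-enoate
Product: 8 methyl 3-[2,3-dimethoxy-5-(methoxymethoxy)phenyl]propanoate
Conditions: H2 (1 atm), 10% Pd/C, EtOAc, rt
Reagents that add atoms: none
Why: heterogeneous catalytic hydrogenation saturates the conjugated C=C, while the aryl ethers and the MOM acetal are inert to H2 over palladium in a neutral aprotic solvent.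

Step 6
Reactants: 8 methyl 3-[2,3-dimethoxy-5-(methoxymethoxy)phenyl]propanoate
Product: 9 3-[2,3-dimethoxy-5-(methoxymethoxy)phenyl]propanoic acid
Conditions: LiOH·H2O, THF/MeOH/H2O, rt; then 1 M HCl to pH 4, 0 °C
Reagents that add atoms: lithium hydroxide, [Li+].[OH-]
Why: ester saponification by hydroxide addition–elimination at the acyl carbon, with the MOM acetal stable to base and to the brief cold acidification that protonates the carboxylate.

Step 7
Reactants: 9 3-[2,3-dimethoxy-5-(methoxymethoxy)phenyl]propanoic acid; 10 N-hydroxyphthalimide
Product: 11 1,3-dioxoisoindolin-2-yl 3-[2,3-dimethoxy-5-(methoxymethoxy)phenyl]propanoate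
Conditions: DIC, DMAP (cat.), CH2Cl2, rt
Reagents that add atoms: none
Why: Steglich-type carbodiimide esterification, in which the O-acylisourea formed from the acid and DIC passes its acyl group through DMAP to the N–OH oxygen under neutral conditions that leave the acetal intact.

Step 8
Reactants: 12 palmitic acid; 10 N-hydroxyphthalimide
Product: 13 1,3-dioxoisoindolin-2-yl hexadecanoate
Conditions: DIC, DMAP (cat.), CH2Cl2, rt
Reagents that add atoms: none
Why: the same Steglich-type carbodiimide esterification, here on an unfunctionalised fatty acid, giving a crystalline redox-active ester.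

Step 9
Reactants: 11 1,3-dioxoisoindolin-2-yl 3-[2,3-dimethoxy-5-(methoxymethoxy)phenyl]propanoate; 13 1,3-dioxoisoindolin-2-yl hexadecanoate
Product: 14 1-heptadecyl-2,3-dimethoxy-5-(methoxymethoxy)benzene
Conditions: 11 (1 equiv), 13 (3 equiv), NiCl2·6H2O (20 mol %), 2,2':6',2''-terpyridine (20 mol %), AgNO3 (0.3 equiv), NMP, Mg anode, reticulated vitreous carbon cathode, undivided cell, constant current, rt
Reagents that add atoms: none
Why: Each N-acyloxyphthalimide takes up one electron, at the silver-coated cathode or from reduced terpyridine–nickel, and the radical anion collapses to phthalimide anion, CO2 and a primary alkyl radical (2-arylethyl from 11, pentadecyl from 13). Low-valent nickel captures one radical to give an alkylnickel species, which after further reduction captures the second; the resulting dialkylnickel complex (formally trivalent) forms C2'–C3' by reductive elimination, while the Mg anode supplies the electrons and is the only species oxidised. The reaction type is the known nickel-electrocatalytic doubly decarboxylative alkyl–alkyl coupling of two redox-active esters, the reductive counterpart of a mixed Kolbe electrolysis, and primary–primary pairs lie within its scope. No ring is closed and no stereocentre is created. The selectivity needed is cross- over homo-coupling between two radicals of nearly equal reactivity; nothing in the substrate biases it, so it is secured statistically by the threefold excess of the cheap ester 13, after which triacontane and other hydrocarbon by-products should elute with hexane ahead of the triether 14. Chemoselectivity rests on the cathodic, near-neutral medium, which should leave the electron-rich trioxygenated ring, the aryl methyl ethers and the MOM acetal untouched, whereas anodic Kolbe conditions would threaten the arene.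

Step 10
Reactants: 14 1-heptadecyl-2,3-dimethoxy-5-(methoxymethoxy)benzene
Product: 15 3-heptadecyl-4,5-dimethoxyphenol
Conditions: conc. HCl (cat.), MeOH, 50 °C
Reagents that add atoms: none
Why: acid-catalysed acetal cleavage (transacetalisation to methanol) frees the phenol, while the aryl methyl ethers, which need strong Lewis acids for cleavage, stay in place.

**Compound list**
1 | 5-bromovanillin (3-bromo-4-hydroxy-5-methoxybenzaldehyde) | COc1cc(C=O)cc(Br)c1O | starting material
2 | 3-bromo-4,5-dimethoxybenzaldehyde | COc1cc(C=O)cc(Br)c1OC | intermediate
3 | 3-bromo-4,5-dimethoxyphenyl formate | COc1cc(OC=O)cc(Br)c1OC | intermediate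
4 | 3-bromo-4,5-dimethoxyphenol | COc1cc(O)cc(Br)c1OC | intermediate
5 | 1-bromo-2,3-dimethoxy-5-(methoxymethoxy)benzene | COc1cc(OCOC)cc(Br)c1OC | intermediate
6 | methyl acrylate | C=CC(=O)OC | starting material
7 | methyl (E)-3-[2,3-dimethoxy-5-(methoxymethoxy)phenyl]prop-2-enoate | COC(=O)/C=C/c1cc(OCOC)cc(OC)c1OC | intermediate
8 | methyl 3-[2,3-dimethoxy-5-(methoxymethoxy)phenyl]propanoate | COC(=O)CCc1cc(OCOC)cc(OC)c1OC | intermediate
9 | 3-[2,3-dimethoxy-5-(methoxymethoxy)phenyl]propanoic acid | OC(=O)CCc1cc(OCOC)cc(OC)c1OC | intermediate
10 | N-hydroxyphthalimide | O=C1c2ccccc2C(=O)N1O | starting material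
11 | 1,3-dioxoisoindolin-2-yl 3-[2,3-dimethoxy-5-(methoxymethoxy)phenyl]propanoate | O=C(CCc1cc(OCOC)cc(OC)c1OC)ON1C(=O)c2ccccc2C1=O | intermediate
12 | palmitic acid (hexadecanoic acid) | CCCCCCCCCCCCCCCC(=O)O | starting material
13 | 1,3-dioxoisoindolin-2-yl hexadecanoate | CCCCCCCCCCCCCCCC(=O)ON1C(=O)c2ccccc2C1=O | intermediate
14 | 1-heptadecyl-2,3-dimethoxy-5-(methoxymethoxy)benzene | CCCCCCCCCCCCCCCCCc1cc(OCOC)cc(OC)c1OC | intermediate
15 | 3-heptadecyl-4,5-dimethoxyphenol | CCCCCCCCCCCCCCCCCc1cc(O)cc(OC)c1OC | target

**Count**
Total steps: 10. Longest linear sequence: 9 steps (steps 1 to 7, 9 and 10); step 8 is a one-step side branch.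

**Steps most likely to fail**

Step 9. The two primary radicals are not told apart at nickel, so homodimerisation, premature reduction to the alkanes and β-hydride elimination to alkenes can use up 11 before it cross-couples. The activated esters can also hydrolyse in wet NMP. The fallback sets out from 8 and comes back at 14, and builds the chain by olefination one bond further out instead of by radical coupling. Reduction of ester 8 with i-Bu2AlH in toluene at −78 °C would give 3-[2,3-dimethoxy-5-(methoxymethoxy)phenyl]propanal F1. A Wittig reaction with the ylide from commercial tetradecyltriphenylphosphonium bromide and NaN(SiMe3)2 in THF would then give 1-[(Z)-heptadec-3-en-1-yl]-2,3-dimethoxy-5-(methoxymethoxy)benzene F2, whose alkene geometry does not matter. Hydrogenation over Pd/C in ethyl acetate would deliver 14.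

Step 4. Oxidative addition into the electron-rich C–Br bond next to a methoxy group is slow, so the catalyst may aggregate to palladium black, or the arylpalladium species may be reduced (hydrodebromination) before the acrylate inserts. The fallback sets out from 5 and comes back at 7, and uses no palladium. Bromine–lithium exchange with n-BuLi in THF at −78 °C would give [2,3-dimethoxy-5-(methoxymethoxy)phenyl]lithium F3. Trapping with DMF and aqueous NH4Cl work-up would give 2,3-dimethoxy-5-(methoxymethoxy)benzaldehyde F4. Horner–Wadsworth–Emmons olefination with trimethyl phosphonoacetate and NaH in THF would then give the E cinnamate 7.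

Step 2. In the Criegee adduct, hydride migration can compete with aryl migration, because the para-methoxy group is twisted out of conjugation by its two ortho neighbours and bromine lowers the electron density of the ring. The aldehyde would then be lost as the benzoic acid, and the freed phenol can be over-oxidised. The fallback sets out from 1 and comes back at 4, and moves the oxidation ahead of the methylation so that a para-phenoxide drives the aryl shift. Dakin oxidation of 1 with H2O2 and aqueous NaOH would pass through 3-bromo-4-hydroxy-5-methoxyphenyl formate F5 to 2-bromo-6-methoxybenzene-1,4-diol F6, which is handled under argon. TBSCl and imidazole in DMF should silylate only the hydroxyl that has no ortho substituent, giving 2-bromo-4-[tert-butyl(dimethyl)silyl]oxy-6-methoxyphenol F7. MeI and K2CO3 in acetone would methylate the remaining flanked hydroxyl to (3-bromo-4,5-dimethoxyphenoxy)-tert-butyl-dimethylsilane F8, and Bu4NF in THF would release 4.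

**Further compounds**
F1 | step 9 | 3-[2,3-dimethoxy-5-(methoxymethoxy)phenyl]propanal | O=CCCc1cc(OCOC)cc(OC)c1OC
F2 | step 9 | 1-[(Z)-heptadec-3-en-1-yl]-2,3-dimethoxy-5-(methoxymethoxy)benzene | CCCCCCCCCCCCC/C=C\CCc1cc(OCOC)cc(OC)c1OC
F3 | step 4 | [2,3-dimethoxy-5-(methoxymethoxy)phenyl]lithium | [Li]c1cc(OCOC)cc(OC)c1OC
F4 | step 4 | 2,3-dimethoxy-5-(methoxymethoxy)benzaldehyde | O=Cc1cc(OCOC)cc(OC)c1OC
F5 | step 2 | 3-bromo-4-hydroxy-5-methoxyphenyl formate | COc1cc(OC=O)cc(Br)c1O
F6 | step 2 | 2-bromo-6-methoxybenzene-1,4-diol | COc1cc(O)cc(Br)c1O
F7 | step 2 | 2-bromo-4-[tert-butyl(dimethyl)silyl]oxy-6-methoxyphenol | COc1cc(O[Si](C)(C)C(C)(C)C)cc(Br)c1O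
F8 | step 2 | (3-bromo-4,5-dimethoxyphenoxy)-tert-butyl-dimethylsilane | COc1cc(O[Si](C)(C)C(C)(C)C)cc(Br)c1OC
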